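## Retrosynthetic overview

1. Rings A (cyclohexene) and B (seven-membered enol lactone) and the (S)-quaternary carbon are made last and together: a [3,3]-acyloxy shift turns an (R)-tertiary propargylic aroate into an (aR)-acyloxy-vinylallene, which undergoes intramolecular Diels–Alder reaction with an ortho-isopropenyl group.
2. Ester C–O bond: acylation of (R)-3-methylpent-1-en-4-yn-3-ol, made by Sharpless epoxidation of (E)-3-methylpent-2-en-4-yn-1-ol and reductive epoxide opening.
3. Aryl–isopropenyl bond: Suzuki coupling on the triflate of a salicylate-type phenol.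
4. Ring E (thiazine 1,1-dioxide): hypotaurine annulation on the naphthoquinone, steered by that phenol. Ring D (quinone): aerobic oxidation of the 5-naphthol of 3,5-dihydroxy-2-naphthoic acid.
5. Ring order: C (bought, with the carbons of D) → D → E → A + B in one operation.

Assumption: the target stereodescriptor is read as (S) at the quaternary carbon; Co(salen) is N,N′-ethylenebis(salicylideneiminato)cobalt, C16H14CoN2O2; naphthalene locants are used for 1, 2, 4 and 5, and locants S-1/N-4 for the naphthothiazines; the (E)-enynol 11 is bought as the single isomer.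

## Route

Step 1
Reactants: 1 3,5-dihydroxy-2-naphthoic acid
Product: 2 allyl 3,5-dihydroxy-2-naphthoate
Conditions: allyl bromide (1.05 equiv), KHCO3 (1.1 equiv), DMF, 25 °C
Reagents that add atoms: allyl bromide, C=CCBr
Why: Carboxylate O-alkylation (SN2), in which hydrogencarbonate deprotonates only the carboxylic acid, so both phenols stay free and the allyl ester masks the acid until step 4.

Step 2
Reactants: 2 allyl 3,5-dihydroxy-2-naphthoate; 3 hypotaurine (2-aminoethanesulfinic acid)
Product: 6 allyl 7-hydroxy-5,10-dioxo-3,4,5,10-tetrahydro-2H-naphtho[2,3-b][1,4]thiazine-8-carboxylate 1,1-dioxide, via quinone 4 (not isolated), via sulfonylhydroquinone 5 (not isolated)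
Conditions: O2 (1 atm), Co(salen) (10 mol %), MeCN, 25 °C; then 3 (1.3 equiv), H2O, air, 25 °C
Reagents that add atoms: dioxygen, O=O
Why: Cobalt–salen aerobic oxidation converts the 5-naphthol into the 5,8-quinone (as in juglone syntheses), then zwitterionic hypotaurine adds through sulfur (sulfinate thia-Michael addition, nitrogen being protonated) at C-7, the carbon β to the C-5 carbonyl that the para ester activates while the para phenol deactivates the C-8 carbonyl, and after aerobic re-oxidation the amine closes the six-membered ring at C-6 (aza-Michael addition) with a second re-oxidation.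

Step 3
Reactants: 6 allyl 7-hydroxy-5,10-dioxo-3,4,5,10-tetrahydro-2H-naphtho[2,3-b][1,4]thiazine-8-carboxylate 1,1-dioxide
Product: 7 allyl 5,10-dioxo-7-{[(trifluoromethyl)sulfonyl]oxy}-3,4,5,10-tetrahydro-2H-naphtho[2,3-b][1,4]thiazine-8-carboxylate 1,1-dioxide
Conditions: PhNTf2 (1.2 equiv), Et3N (2 equiv), DMAP (10 mol %), CH2Cl2, 0 → 25 °C
Reagents that add atoms: N-phenyl-bis(trifluoromethanesulfonimide), O=S(=O)(N(c1ccccc1)S(=O)(=O)C(F)(F)F)C(F)(F)F
Why: Chemoselective O-triflation of the acidic phenol with a mild triflyl donor (aryl triflate formation), the vinylogous sulfonyl-amide N–H being too poor a nucleophile to compete.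

Step 4
Reactants: 7 allyl 5,10-dioxo-7-{[(trifluoromethyl)sulfonyl]oxy}-3,4,5,10-tetrahydro-2H-naphtho[2,3-b][1,4]thiazine-8-carboxylate 1,1-dioxide; 8 isopropenylboronic acid pinacol ester
Product: 10 5,10-dioxo-7-(prop-1-en-2-yl)-3,4,5,10-tetrahydro-2H-naphtho[2,3-b][1,4]thiazine-8-carboxylic acid 1,1-dioxide, via allyl ester 9 (not isolated)
Conditions: 8 (1.5 equiv), Pd(PPh3)4 (5 mol %), CsF (3 equiv), 1,4-dioxane, 80 °C; then morpholine (5 equiv), 25 °C; citric acid work-up
Reagents that add atoms: none
Why: Suzuki–Miyaura coupling of the electron-poor aryl triflate under anhydrous fluoride activation installs the isopropenyl group, and the same zerovalent palladium then cleaves the allyl ester by π-allyl transfer to morpholine (Tsuji–Trost deallylation), so the quinone never meets aqueous hydroxide.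

Step 5
Reactants: 11 (E)-3-methylpent-2-en-4-yn-1-ol
Product: 12 [(2S,3S)-3-ethynyl-3-methyloxiran-2-yl]methanol
Conditions: Ti(OiPr)4 (10 mol %), L-(+)-diisopropyl tartrate (12 mol %), t-BuOOH (2 equiv), 4 Å MS, CH2Cl2, −20 °C
Reagents that add atoms: tert-butyl hydroperoxide, CC(C)(C)OO
Why: Sharpless asymmetric epoxidation, in which L-(+)-tartrate directs the titanium-bound peroxide to the alkene face that gives the (2S,3S)-epoxide and so fixes the configuration of the future tertiary carbinol carbon.

Step 6
Reactants: 12 [(2S,3S)-3-ethynyl-3-methyloxiran-2-yl]methanol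
Product: 14 (R)-3-methylpent-1-en-4-yn-3-ol, via epoxy iodide 13 (not isolated)
Conditions: PPh3, I2, imidazole, THF, 0 °C; then Zn dust, AcOH, EtOH, 25 °C
Reagents that add atoms: none
Why: Appel iodination followed by zinc-mediated reductive ring opening (β-elimination of the organozinc onto the epoxide, the classic transposition of a 2,3-epoxy alcohol to a tertiary allylic alcohol) leaves the C–O bond at the stereocentre untouched, so (3S) in 12 becomes (R) in 14 only through the change in substituent priorities.

Step 7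
Reactants: 10 5,10-dioxo-7-(prop-1-en-2-yl)-3,4,5,10-tetrahydro-2H-naphtho[2,3-b][1,4]thiazine-8-carboxylic acid 1,1-dioxide; 14 (R)-3-methylpent-1-en-4-yn-3-ol
Product: 16 (3R)-3-methylpent-1-en-4-yn-3-yl 5,10-dioxo-7-(prop-1-en-2-yl)-3,4,5,10-tetrahydro-2H-naphtho[2,3-b][1,4]thiazine-8-carboxylate 1,1-dioxide, via acid chloride 15 (not isolated)
Conditions: 1-chloro-N,N,2-trimethylprop-1-en-1-amine (1.2 equiv), CH2Cl2, 0 → 25 °C; then 14 (1.5 equiv), DMAP (20 mol %), pyridine, 40 °C
Reagents that add atoms: none
Why: Neutral acid chloride formation with the Ghosez chloroenamine and DMAP-catalysed acyl transfer (nucleophilic catalysis) esterify the tertiary propargylic alcohol without touching its C–O bond, so the (R) configuration is retained.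

Step 8
Reactants: 16 (3R)-3-methylpent-1-en-4-yn-3-yl 5,10-dioxo-7-(prop-1-en-2-yl)-3,4,5,10-tetrahydro-2H-naphtho[2,3-b][1,4]thiazine-8-carboxylate 1,1-dioxide
Product: 18 CNP0348176.1 (the (S)-configured pentacyclic enol lactone of the target SMILES), via allenyl ester 17 (not isolated)
Conditions: AgSbF6 (5 mol %), CH2Cl2, 0 → 25 °C; basic alumina plug; then PhCl (0.005 M), BHT, 110 °C
Reagents that add atoms: none
Why: Proposed new method: the silver salt triggers a suprafacial [3,3]-acyloxy shift (propargyl ester to allenyl ester rearrangement, a 1,3-acyloxy migration) that converts the (R)-carbinol into the (aR)-1-acyloxy-vinylallene 17, whose ester tether can deliver the isopropenyl dienophile only to the allene face bearing oxygen and only with the arene exo, so that the thermal intramolecular Diels–Alder reaction, run after the silver is removed, closes rings A and B at once and turns the axial chirality into the (S)-quaternary centre; the closest known chemistry is the silver- or rhodium-catalysed 1,3-acyloxy migration of enynyl esters followed by [4+2] cycloaddition of the vinylallene so formed.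

## Compound list

1 | 3,5-dihydroxy-2-naphthoic acid | OC(=O)c1cc2cccc(O)c2cc1O | starting material
2 | allyl 3,5-dihydroxy-2-naphthoate | C=CCOC(=O)c1cc2cccc(O)c2cc1O | intermediate
3 | hypotaurine (2-aminoethanesulfinic acid) | NCCS(=O)O | starting material
4 | allyl 3-hydroxy-5,8-dioxo-5,8-dihydronaphthalene-2-carboxylate | C=CCOC(=O)c1cc2C(=O)C=CC(=O)c2cc1O | intermediate
5 | allyl 7-[(2-aminoethyl)sulfonyl]-3,5,8-trihydroxynaphthalene-2-carboxylate | C=CCOC(=O)c1cc2c(O)c(S(=O)(=O)CCN)cc(O)c2cc1O | intermediate
6 | allyl 7-hydroxy-5,10-dioxo-3,4,5,10-tetrahydro-2H-naphtho[2,3-b][1,4]thiazine-8-carboxylate 1,1-dioxide | C=CCOC(=O)c1cc2C(=O)C3=C(NCCS3(=O)=O)C(=O)c2cc1O | intermediate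
7 | allyl 5,10-dioxo-7-{[(trifluoromethyl)sulfonyl]oxy}-3,4,5,10-tetrahydro-2H-naphtho[2,3-b][1,4]thiazine-8-carboxylate 1,1-dioxide | C=CCOC(=O)c1cc2C(=O)C3=C(NCCS3(=O)=O)C(=O)c2cc1OS(=O)(=O)C(F)(F)F | intermediate
8 | isopropenylboronic acid pinacol ester (4,4,5,5-tetramethyl-2-(prop-1-en-2-yl)-1,3,2-dioxaborolane) | CC(=C)B1OC(C)(C)C(C)(C)O1 | starting material
9 | allyl 5,10-dioxo-7-(prop-1-en-2-yl)-3,4,5,10-tetrahydro-2H-naphtho[2,3-b][1,4]thiazine-8-carboxylate 1,1-dioxide | C=CCOC(=O)c1cc2C(=O)C3=C(NCCS3(=O)=O)C(=O)c2cc1C(C)=C | intermediate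
10 | 5,10-dioxo-7-(prop-1-en-2-yl)-3,4,5,10-tetrahydro-2H-naphtho[2,3-b][1,4]thiazine-8-carboxylic acid 1,1-dioxide | OC(=O)c1cc2C(=O)C3=C(NCCS3(=O)=O)C(=O)c2cc1C(C)=C | intermediate
11 | (E)-3-methylpent-2-en-4-yn-1-ol | OC/C=C(\C)C#C | starting material
12 | [(2S,3S)-3-ethynyl-3-methyloxiran-2-yl]methanol | OC[C@@H]1O[C@@]1(C)C#C | intermediate
13 | (2S,3R)-2-ethynyl-3-(iodomethyl)-2-methyloxirane | IC[C@@H]1O[C@@]1(C)C#C | intermediate
14 | (R)-3-methylpent-1-en-4-yn-3-ol | C=C[C@@](C)(O)C#C | intermediate
15 | 5,10-dioxo-7-(prop-1-en-2-yl)-3,4,5,10-tetrahydro-2H-naphtho[2,3-b][1,4]thiazine-8-carbonyl chloride 1,1-dioxide | ClC(=O)c1cc2C(=O)C3=C(NCCS3(=O)=O)C(=O)c2cc1C(C)=C | intermediate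
16 | (3R)-3-methylpent-1-en-4-yn-3-yl 5,10-dioxo-7-(prop-1-en-2-yl)-3,4,5,10-tetrahydro-2H-naphtho[2,3-b][1,4]thiazine-8-carboxylate 1,1-dioxide | C=C[C@@](C)(OC(=O)c1cc2C(=O)C3=C(NCCS3(=O)=O)C(=O)c2cc1C(C)=C)C#C | intermediate
17 | (aR)-3-methylpenta-1,2,4-trien-1-yl 5,10-dioxo-7-(prop-1-en-2-yl)-3,4,5,10-tetrahydro-2H-naphtho[2,3-b][1,4]thiazine-8-carboxylate 1,1-dioxide | C=CC(C)=[C@]=C([H])OC(=O)c1cc2C(=O)C3=C(NCCS3(=O)=O)C(=O)c2cc1C(C)=C | intermediate
18 | CNP0348176.1, (S)-configured at the quaternary carbon joining rings A, B and C | CC1=CCC[C@]2(C)C1=COC(=O)c1cc3c(cc12)C(=O)C1=C(C3=O)S(=O)(=O)CCN1 | target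

## Step count

Total steps: 8. Longest linear sequence: 6 (steps 1, 2, 3, 4, 7, 8).

## Steps most likely to fail, with fallbacks

**Step 8 (rearrangement/cycloaddition).** The silver salt may open ionic pathways, the ester-tethered cycloaddition may be slow, and the allenyl ester may racemise before it cyclises. The fallback sets out from acid chloride 15 and gives up the relay of chirality. 15 is esterified (pyridine, DMAP) with commercial racemic 3-methylpent-1-en-4-yn-3-ol to the racemic 3-methylpent-1-en-4-yn-3-yl ester F1. F1 is taken through the same rearrangement and cycloaddition under forcing conditions that are now allowed (AgSbF6 or Cu(MeCN)4BF4 left in the hot PhCl solution) to the racemic lactone F2. Preparative chromatography on a chiral stationary phase (supercritical CO2/MeOH) then gives the single enantiomer, and the fallback comes back to the route at 18.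

**Step 2 (quinone formation and hypotaurine annulation).** If nitrogen rather than sulfur attacks first, the wrong thiazine regioisomer forms, and such annulations are often low-yielding. The fallback sets out from quinone 4 (isolated after the oxygen stage) and hypotaurine 3. Compound 3 is N-protected (Boc2O, NaOH, dioxane/H2O) to sodium 2-[(tert-butoxycarbonyl)amino]ethanesulfinate F3, whose only nucleophilic atom is sulfur. F3 adds to 4 in AcOH/MeCN–H2O and the adduct is re-oxidised in the same flask (air, Co(salen)) to allyl 7-({2-[(tert-butoxycarbonyl)amino]ethyl}sulfonyl)-3-hydroxy-5,8-dioxo-5,8-dihydronaphthalene-2-carboxylate F4. CF3CO2H then frees the amine, NaOAc under air closes and re-oxidises the ring, and the fallback comes back to the route at 6.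

**Step 6 (iodination and zinc fragmentation).** The allylic-type epoxy iodide is labile and the product is a volatile, water-miscible C6 carbinol, so material can be lost. The fallback sets out from epoxy alcohol 12 and replaces the halide/zinc sequence by a carbonyl-based transposition. Oxidation (Dess–Martin periodinane, NaHCO3, CH2Cl2) gives (2R,3S)-3-ethynyl-3-methyloxirane-2-carbaldehyde F5. The Wharton reaction (N2H4·H2O, catalytic AcOH, MeOH, 0 °C) then opens the epoxide with loss of nitrogen, again without touching the tertiary C–O bond, and the fallback comes back to the route at 14.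

## Further compounds

F1 | step 8 | racemic 3-methylpent-1-en-4-yn-3-yl 5,10-dioxo-7-(prop-1-en-2-yl)-3,4,5,10-tetrahydro-2H-naphtho[2,3-b][1,4]thiazine-8-carboxylate 1,1-dioxide | C=CC(C)(OC(=O)c1cc2C(=O)C3=C(NCCS3(=O)=O)C(=O)c2cc1C(C)=C)C#C
F2 | step 8 | racemic form of 18 | CC1=CCCC2(C)C1=COC(=O)c1cc3c(cc12)C(=O)C1=C(C3=O)S(=O)(=O)CCN1
F3 | step 2 | sodium 2-[(tert-butoxycarbonyl)amino]ethanesulfinate | CC(C)(C)OC(=O)NCCS(=O)[O-].[Na+]
F4 | step 2 | allyl 7-({2-[(tert-butoxycarbonyl)amino]ethyl}sulfonyl)-3-hydroxy-5,8-dioxo-5,8-dihydronaphthalene-2-carboxylate | C=CCOC(=O)c1cc2C(=O)C(S(=O)(=O)CCNC(=O)OC(C)(C)C)=CC(=O)c2cc1O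
F5 | step 6 | (2R,3S)-3-ethynyl-3-methyloxirane-2-carbaldehyde | O=C[C@@H]1O[C@@]1(C)C#C
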